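**Retrosynthetic overview**

1. The target comes from one global hydrogenation/hydrogenolysis of a cis-4,6-dialkenyl-2-phenyl-1,3-dioxane whose phenol is a benzyl ether.
2. The non-1-enyl arm comes from cross-metathesis of a terminal vinyl group with non-1-ene.
3. Key step: the styryl/vinyl diene comes from an enantioselective ring-opening/cross-metathesis of a meso bridged cyclopentene acetal with a vinylguaiacol ether. The syn-1,3-diol is inherited from the meso ring; the catalyst decides which carbinol carries which arm.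
4. The meso acetal comes from cis-cyclopent-4-ene-1,3-diol and a benzaldehyde acetal; the styrene comes from 2-methoxy-4-vinylphenol, a bulk flavour chemical.
5. Ring order: the arene is bought; the only ring made is the temporary 1,3-dioxane bridge (step 2), and the cyclopentene is then opened (step 3). No ring has to be built for the target.

Assumption: the sense of induction in step 3 is not predictable for this new substrate; the route is written with the (S)-biphenolate complex given in step 3, and its (R)-enantiomer is used instead if a first run (chiral HPLC against a racemate, Mosher analysis after acetal methanolysis) shows the mirror-image product. The acetal carbon is a stereocentre that is excised in step 5; it is drawn as formed (phenyl anti to the former alkene bridge).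

**Route**

Step 1
Reactants: 1 para-vinylguaiacol (2-methoxy-4-vinylphenol)
Product: 2 benzyl 4-ethenyl-2-methoxyphenyl ether
Conditions: BnBr (1.1 equiv), K2CO3 (1.5 equiv), BHT (trace), DMF, rt
Reagents that add atoms: benzyl bromide, BrCc1ccccc1
Why: Williamson ether synthesis (SN2 of the phenoxide on benzyl bromide); the benzyl group keeps the acidic phenol away from the molybdenum alkylidene of step 3 and falls off in step 5 at no extra cost.

Step 2
Reactants: 3 cis-cyclopent-4-ene-1,3-diol (meso)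
Product: 4 (1R,5S)-3-phenyl-2,4-dioxabicyclo[3.2.1]oct-6-ene (meso; phenyl equatorial on the dioxane chair, acetal hydrogen pointing toward the C6=C7 bridge)
Conditions: PhCH(OMe)2 (1.2 equiv), PPTS (5 mol%), toluene, 50 °C, reduced pressure (MeOH removed); Et3N quench
Reagents that add atoms: benzaldehyde dimethyl acetal, COC(OC)c1ccccc1
Why: acid-catalysed transacetalisation driven by methanol removal bridges the cis-diol and places phenyl in the only unhindered (equatorial) position; no chirality is created, and the one-atom bridge adds the ring strain that a plain cyclopentene lacks for ring-opening metathesis.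

Step 3
Reactants: 4 (1R,5S)-3-phenyl-2,4-dioxabicyclo[3.2.1]oct-6-ene, 2 benzyl 4-ethenyl-2-methoxyphenyl ether
Product: 5 (2S,4R,6S)-4-[(E)-2-(4-benzyloxy-3-methoxyphenyl)ethenyl]-6-ethenyl-2-phenyl-1,3-dioxane (4,6-cis; 2-phenyl trans to both alkenyl groups)
Conditions: Mo(=N-2,6-iPr2C6H3)(=CHCMe2Ph)[(S)-3,3'-tBu2-5,5',6,6'-Me4-biphenyl-2,2'-diolate] (5 mol%), C6H6, 22 °C, N2; the bicyclic acetal added slowly to a twofold excess of the styrene, surplus styrene recovered
Reagents that add atoms: none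
Why: Proposed new method: the chiral molybdenum alkylidene in its ArCH= form adds to the strained bridged alkene of meso 4 from the face of the CH2 bridge, and the biphenolate pocket selects one of the two enantiotopic alkene carbons; strain-releasing cycloreversion opens the ring, and the new alkylidene then takes the CH2 terminus of a molecule of 2 as its vinyl group while the ArCH= unit returns to molybdenum, so the net reaction is a 1:1 addition of 2 across the cleaved C=C bond in which every atom of 4 and of 2 ends up in 5; the syn-1,3-dioxygen pattern is inherited from the meso ring and the absolute configuration (styryl on the carbinol carbon that becomes C3 of the target) is set in this single event; the closest known reaction type is catalytic asymmetric ring-opening/cross-metathesis of meso norbornenes and of 8-oxa- and 8-azabicyclo[3.2.1]oct-6-enes with styrenes, and dialkylsilylene-bridged analogues of 4 are reported ring-opening metathesis polymerisation monomers.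

Step 4
Reactants: 5 (2S,4R,6S)-4-[(E)-2-(4-benzyloxy-3-methoxyphenyl)ethenyl]-6-ethenyl-2-phenyl-1,3-dioxane, 6 non-1-ene
Product: 7 (2S,4R,6S)-4-[(E)-2-(4-benzyloxy-3-methoxyphenyl)ethenyl]-6-[(E)-non-1-en-1-yl]-2-phenyl-1,3-dioxane
Conditions: second-generation Hoveyda–Grubbs catalyst RuCl2(H2IMes)(=CH-C6H4-2-OiPr) (5 mol%), non-1-ene in fivefold excess, CH2Cl2, 40 °C
Reagents that add atoms: none
Why: olefin cross-metathesis at the terminal vinyl group, which reacts far faster than the internal conjugated styryl alkene, is driven by loss of ethylene; the E/Z ratio of the new alkene is irrelevant (drawn E) and no stereocentre is touched.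

Step 5
Reactants: 7 (2S,4R,6S)-4-[(E)-2-(4-benzyloxy-3-methoxyphenyl)ethenyl]-6-[(E)-non-1-en-1-yl]-2-phenyl-1,3-dioxane
Product: 9 (3S,5R)-1-(4-hydroxy-3-methoxyphenyl)tetradecane-3,5-diol, via saturated O-benzyl benzylidene acetal 8 (not isolated)
Conditions: H2 (1 atm), 10% Pd/C, EtOAc, rt, 1 h; then MeOH, Pd(OH)2/C, AcOH (cat.), H2 (1 atm), rt, 12 h
Reagents that add atoms: none
Why: heterogeneous catalytic hydrogenation saturates both alkenes first in neutral EtOAc (giving 8, no longer allylic), after which hydrogenolysis removes the aryl benzyl ether and the benzylidene acetal as toluene; the two C–O stereocentres are not involved, so the syn (3S,5R) diol is delivered.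

**Compound list**

1 | para-vinylguaiacol (2-methoxy-4-vinylphenol) | C=Cc1ccc(O)c(OC)c1 | starting material
2 | benzyl 4-ethenyl-2-methoxyphenyl ether | C=Cc1ccc(OCc2ccccc2)c(OC)c1 | intermediate
3 | cis-cyclopent-4-ene-1,3-diol (meso) | O[C@H]1C[C@@H](O)C=C1 | starting material
4 | (1R,5S)-3-phenyl-2,4-dioxabicyclo[3.2.1]oct-6-ene (meso, phenyl equatorial) | C1=C[C@@H]2C[C@H]1O[C@@H](c1ccccc1)O2 | intermediate
5 | (2S,4R,6S)-4-[(E)-2-(4-benzyloxy-3-methoxyphenyl)ethenyl]-6-ethenyl-2-phenyl-1,3-dioxane | C=C[C@@H]1C[C@H](/C=C/c2ccc(OCc3ccccc3)c(OC)c2)O[C@@H](c2ccccc2)O1 | intermediate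
6 | non-1-ene | C=CCCCCCCC | starting material
7 | (2S,4R,6S)-4-[(E)-2-(4-benzyloxy-3-methoxyphenyl)ethenyl]-6-[(E)-non-1-en-1-yl]-2-phenyl-1,3-dioxane | CCCCCCC/C=C/[C@@H]1C[C@H](/C=C/c2ccc(OCc3ccccc3)c(OC)c2)O[C@@H](c2ccccc2)O1 | intermediate
8 | (2S,4S,6R)-4-[2-(4-benzyloxy-3-methoxyphenyl)ethyl]-6-nonyl-2-phenyl-1,3-dioxane | CCCCCCCCC[C@@H]1C[C@H](CCc2ccc(OCc3ccccc3)c(OC)c2)O[C@@H](c2ccccc2)O1 | intermediate
9 | (3S,5R)-1-(4-hydroxy-3-methoxyphenyl)tetradecane-3,5-diol | CCCCCCCCC[C@@H](O)C[C@@H](O)CCc1ccc(O)c(OC)c1 | target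

**Step count**

Total steps: 5. Longest linear sequence: 4 (steps 2, 3, 4, 5); step 1 is a one-step branch.

**Steps most likely to fail, and fallbacks**

Step 3 is the main risk: the level and sense of enantioselection on a carbocyclic bridged cyclopentene are untested, and ring-opening polymerisation of 4 competes. The fallback breaks the symmetry enzymatically after oxidative ring cleavage; it sets out from 4 and comes back at 5. Ozonolysis of 4 (O3, CH2Cl2/MeOH, −78 °C, stopped when the alkene is consumed; then NaBH4) gives the meso diol [(4R,6S)-2-phenyl-1,3-dioxane-4,6-diyl]dimethanol F1. Lipase-catalysed mono-acetylation with vinyl acetate then gives [6-(hydroxymethyl)-2-phenyl-1,3-dioxan-4-yl]methyl acetate F2, with the free CH2OH on the future C3 side; lipase hydrolysis of the diacetate gives the opposite monoacetate, so the needed one is accessible either way. NaHCO3-buffered Dess–Martin oxidation gives the aldehyde 6-(acetoxymethyl)-2-phenyl-1,3-dioxane-4-carbaldehyde F3. Horner–Wadsworth–Emmons olefination with diethyl [4-(benzyloxy)-3-methoxybenzyl]phosphonate and NaH gives the (E)-styryl acetate {6-[(E)-2-(4-benzyloxy-3-methoxyphenyl)ethenyl]-2-phenyl-1,3-dioxan-4-yl}methyl acetate F4. K2CO3/MeOH gives the alcohol {6-[(E)-2-(4-benzyloxy-3-methoxyphenyl)ethenyl]-2-phenyl-1,3-dioxan-4-yl}methanol F5. A second Dess–Martin oxidation gives 6-[(E)-2-(4-benzyloxy-3-methoxyphenyl)ethenyl]-2-phenyl-1,3-dioxane-4-carbaldehyde F6, and Wittig methylenation (Ph3PCH3Br, KOtBu) returns 5.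

Step 2 is the second risk: the bridged benzylidene acetal may form reluctantly or be labile, because the C–O bridge is tighter than a silicon bridge and the diol is bis-allylic. The fallback uses a silicon bridge and a fluoride end-game; it sets out from 3 and comes back at 9. tBu2Si(OTf)2 and 2,6-lutidine in CH2Cl2 at 0 °C give 3,3-di-tert-butyl-2,4-dioxa-3-silabicyclo[3.2.1]oct-6-ene F7. The step 3 conditions with 2 then give (4R,6S)-2,2-di-tert-butyl-4-[(E)-2-(4-benzyloxy-3-methoxyphenyl)ethenyl]-6-ethenyl-1,3,2-dioxasilinane F8. The step 4 conditions with 6 give (4R,6S)-2,2-di-tert-butyl-4-[(E)-2-(4-benzyloxy-3-methoxyphenyl)ethenyl]-6-[(E)-non-1-en-1-yl]-1,3,2-dioxasilinane F9. H2 over Pd/C gives (4S,6R)-2,2-di-tert-butyl-4-[2-(4-hydroxy-3-methoxyphenyl)ethyl]-6-nonyl-1,3,2-dioxasilinane F10, and HF·pyridine in THF releases 9.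

Step 4 is the third risk: the ruthenium alkylidene formed at the vinyl group can attack the styryl alkene (scrambling, or ring closure back toward 4). The fallback avoids metathesis; it sets out from 5 and comes back at 8. 9-BBN in THF hydroborates only the terminal vinyl group, giving the B-alkyl borane 9-{2-[(2S,4R,6R)-6-[(E)-2-(4-benzyloxy-3-methoxyphenyl)ethenyl]-2-phenyl-1,3-dioxan-4-yl]ethyl}-9-borabicyclo[3.3.1]nonane F11. Alkyl–alkyl Suzuki–Miyaura coupling with 1-bromoheptane (Pd(OAc)2, PCy3, K3PO4·H2O, THF, rt) gives (2S,4R,6R)-4-[(E)-2-(4-benzyloxy-3-methoxyphenyl)ethenyl]-6-nonyl-2-phenyl-1,3-dioxane F12, which is hydrogenated to 8 under the step 5 conditions and carried on to 9.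

**Further compounds**

F1 | step 3 | meso [(4R,6S)-2-phenyl-1,3-dioxane-4,6-diyl]dimethanol, phenyl trans to both CH2OH groups | OC[C@@H]1C[C@H](CO)O[C@@H](c2ccccc2)O1
F2 | step 3 | [6-(hydroxymethyl)-2-phenyl-1,3-dioxan-4-yl]methyl acetate, free CH2OH on the future C3 side | CC(=O)OC[C@@H]1C[C@H](CO)O[C@@H](c2ccccc2)O1
F3 | step 3 | 6-(acetoxymethyl)-2-phenyl-1,3-dioxane-4-carbaldehyde | CC(=O)OC[C@@H]1C[C@H](C=O)O[C@@H](c2ccccc2)O1
F4 | step 3 | {6-[(E)-2-(4-benzyloxy-3-methoxyphenyl)ethenyl]-2-phenyl-1,3-dioxan-4-yl}methyl acetate | CC(=O)OC[C@@H]1C[C@H](/C=C/c2ccc(OCc3ccccc3)c(OC)c2)O[C@@H](c2ccccc2)O1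
F5 | step 3 | {6-[(E)-2-(4-benzyloxy-3-methoxyphenyl)ethenyl]-2-phenyl-1,3-dioxan-4-yl}methanol | OC[C@@H]1C[C@H](/C=C/c2ccc(OCc3ccccc3)c(OC)c2)O[C@@H](c2ccccc2)O1
F6 | step 3 | 6-[(E)-2-(4-benzyloxy-3-methoxyphenyl)ethenyl]-2-phenyl-1,3-dioxane-4-carbaldehyde | O=C[C@@H]1C[C@H](/C=C/c2ccc(OCc3ccccc3)c(OC)c2)O[C@@H](c2ccccc2)O1
F7 | step 2 | 3,3-di-tert-butyl-2,4-dioxa-3-silabicyclo[3.2.1]oct-6-ene (meso) | C1=C[C@@H]2C[C@H]1O[Si](C(C)(C)C)(C(C)(C)C)O2
F8 | step 2 | (4R,6S)-2,2-di-tert-butyl-4-[(E)-2-(4-benzyloxy-3-methoxyphenyl)ethenyl]-6-ethenyl-1,3,2-dioxasilinane | C=C[C@@H]1C[C@H](/C=C/c2ccc(OCc3ccccc3)c(OC)c2)O[Si](C(C)(C)C)(C(C)(C)C)O1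
F9 | step 2 | (4R,6S)-2,2-di-tert-butyl-4-[(E)-2-(4-benzyloxy-3-methoxyphenyl)ethenyl]-6-[(E)-non-1-en-1-yl]-1,3,2-dioxasilinane | CCCCCCC/C=C/[C@@H]1C[C@H](/C=C/c2ccc(OCc3ccccc3)c(OC)c2)O[Si](C(C)(C)C)(C(C)(C)C)O1
F10 | step 2 | (4S,6R)-2,2-di-tert-butyl-4-[2-(4-hydroxy-3-methoxyphenyl)ethyl]-6-nonyl-1,3,2-dioxasilinane | CCCCCCCCC[C@@H]1C[C@H](CCc2ccc(O)c(OC)c2)O[Si](C(C)(C)C)(C(C)(C)C)O1
F11 | step 4 | 9-{2-[(2S,4R,6R)-6-[(E)-2-(4-benzyloxy-3-methoxyphenyl)ethenyl]-2-phenyl-1,3-dioxan-4-yl]ethyl}-9-borabicyclo[3.3.1]nonane | C1CCC2CCCC1B2CC[C@@H]3C[C@H](/C=C/c4ccc(OCc5ccccc5)c(OC)c4)O[C@@H](c4ccccc4)O3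
F12 | step 4 | (2S,4R,6R)-4-[(E)-2-(4-benzyloxy-3-methoxyphenyl)ethenyl]-6-nonyl-2-phenyl-1,3-dioxane | CCCCCCCCC[C@@H]1C[C@H](/C=C/c2ccc(OCc3ccccc3)c(OC)c2)O[C@@H](c2ccccc2)O1
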